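**Retrosynthetic overview**
1. Target ⇒ its 7‑O‑TIPS ether (final desilylation under buffered, non‑basic conditions).
2. Both prenyl groups ⇒ double Stille coupling of prenylSnBu3 with an (S)‑3',5'‑dibromoflavanone.
3. C2–aryl bond and the only stereocentre ⇒ Rh‑catalysed asymmetric 1,4‑addition of (3,5‑dibromo‑4‑methoxyphenyl)boronic acid to 7‑silyloxychromone.
4. Boronic acid ⇒ sterically controlled Ir C–H borylation of 2,6‑dibromoanisole.
5. No ring is constructed: the benzopyranone bicycle is bought intact as 7‑hydroxychromone, and only C2 is created.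

**Assumption:** the target is the (2S) enantiomer (CIP assignment from the given SMILES). The (S)‑ligand in Step 3 is assigned by analogy with the Hayashi model ((S)‑biaryl bisphosphine gives (S)‑3‑arylcyclohexanone, which maps onto (2S)‑flavanone). This should be confirmed by chiral HPLC/CD on compound 7, and the (R)‑ligand used if the sense is reversed.

**Step 1**
Reactants: 1, 2,6‑dibromoanisole; 2, bis(pinacolato)diboron
Product: 3, (3,5‑dibromo‑4‑methoxyphenyl)boronic acid
Conditions: [Ir(OMe)(cod)]2 (1.5 mol %), dtbpy (3 mol %), B2pin2 (1.0 equiv), THF, 80 °C; then NaIO4, 1 M aq HCl, THF/H2O, rt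
Reagents that add atoms: B2pin2, CC1(C)OB(OC1(C)C)B1OC(C)(C)C(C)(C)O1 (boron); water, O (boronic acid OH groups)
Why: Ir‑catalysed aromatic C–H borylation occurs only at C4, the one C–H not ortho to a substituent, tolerates aryl bromides, and the pinacol ester is cleaved in the same pot by periodate oxidative hydrolysis.

**Step 2**
Reactants: 4, 7‑hydroxy‑4H‑chromen‑4‑one; 5, chlorotriisopropylsilane
Product: 6, 7‑(triisopropylsilyloxy)‑4H‑chromen‑4‑one
Conditions: TIPSCl, imidazole, DMF, 0 °C → rt
Reagents that add atoms: TIPSCl, CC(C)[Si](Cl)(C(C)C)C(C)C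
Why: Standard phenol silylation masks the acidic 7‑OH, which would otherwise protonate the aryl–Rh species and deactivate the chromone as its phenoxide; TIPS comes off later without base or strong acid.

**Step 3**
Reactants: 6, 7‑(triisopropylsilyloxy)‑4H‑chromen‑4‑one; 3, (3,5‑dibromo‑4‑methoxyphenyl)boronic acid (1.8 equiv)
Product: 7, (2S)‑2‑(3,5‑dibromo‑4‑methoxyphenyl)‑7‑(triisopropylsilyloxy)chroman‑4‑one
Conditions: [Rh(OH)(cod)]2 (1.5 mol %), (S)‑MeO‑F12‑BIPHEP (3.3 mol %), CH2Cl2/H2O (10:1), 35–40 °C
Reagents that add atoms: boronic acid 3, COc1c(Br)cc(B(O)O)cc1Br (aryl group)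
Why: Hayashi–Miyaura asymmetric 1,4‑addition, in which the aryl–Rh(I) complex of the electron‑poor (S)‑bisphosphine adds to one enantioface of the chromone C2=C3 bond and the Rh enolate is protonated by water, setting C2 as (S); the C–Br bonds are inert to Rh(I) at this temperature, and the product can be recrystallised to raise ee if needed.

**Step 4**
Reactants: 7, (2S)‑dibromoflavanone; 8, tributyl(3‑methylbut‑2‑en‑1‑yl)stannane (3 equiv)
Product: 9, (2S)‑2‑[4‑methoxy‑3,5‑bis(3‑methylbut‑2‑en‑1‑yl)phenyl]‑7‑(triisopropylsilyloxy)chroman‑4‑one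
Conditions: Pd(PPh3)4 (10 mol %), degassed toluene, 100 °C; tin removed on K2CO3/silica
Reagents that add atoms: prenylSnBu3, CCCC[Sn](CCCC)(CCCC)CC=C(C)C (two prenyl groups)
Why: Twofold Stille coupling gives the linear prenyl arene by reductive elimination at the less hindered allyl terminus, and the base‑free, aprotic conditions avoid the enolate/retro‑oxa‑Michael pathway that racemises flavanones.

**Step 5**
Reactants: 9, TIPS‑protected diprenylflavanone
Product: 10, abyssinone IV 4'‑OMe ether, (2S)‑7‑hydroxy‑2‑[4‑methoxy‑3,5‑bis(3‑methylbut‑2‑en‑1‑yl)phenyl]chroman‑4‑one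
Conditions: TBAF/AcOH (1:1), THF, 0 °C
Reagents that add atoms: none
Why: Fluoride desilylation of the aryl silyl ether, buffered with acetic acid so no free base opens the pyranone ring, leaves the C2 stereocentre, prenyl alkenes and aryl methyl ether untouched.

**Compound list**
1 | 2,6‑dibromoanisole | COc1c(Br)cccc1Br | starting material
2 | bis(pinacolato)diboron | CC1(C)OB(OC1(C)C)B1OC(C)(C)C(C)(C)O1 | starting material
3 | (3,5‑dibromo‑4‑methoxyphenyl)boronic acid | COc1c(Br)cc(B(O)O)cc1Br | intermediate
4 | 7‑hydroxy‑4H‑chromen‑4‑one | O=c1ccoc2cc(O)ccc12 | starting material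
5 | chlorotriisopropylsilane | CC(C)[Si](Cl)(C(C)C)C(C)C | starting material
6 | 7‑(triisopropylsilyloxy)‑4H‑chromen‑4‑one | O=c1ccoc2cc(O[Si](C(C)C)(C(C)C)C(C)C)ccc12 | intermediate
7 | (2S)‑2‑(3,5‑dibromo‑4‑methoxyphenyl)‑7‑(triisopropylsilyloxy)chroman‑4‑one | COc1c(Br)cc([C@@H]2CC(=O)c3ccc(O[Si](C(C)C)(C(C)C)C(C)C)cc3O2)cc1Br | intermediate
8 | tributyl(3‑methylbut‑2‑en‑1‑yl)stannane | CCCC[Sn](CCCC)(CCCC)CC=C(C)C | starting material
9 | (2S)‑2‑[4‑methoxy‑3,5‑bis(3‑methylbut‑2‑en‑1‑yl)phenyl]‑7‑(triisopropylsilyloxy)chroman‑4‑one | COc1c(CC=C(C)C)cc([C@@H]2CC(=O)c3ccc(O[Si](C(C)C)(C(C)C)C(C)C)cc3O2)cc1CC=C(C)C | intermediate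
10 | abyssinone IV 4'‑OMe ether, (2S) | COc1c(CC=C(C)C)cc([C@@H]2CC(=O)c3ccc(O)cc3O2)cc1CC=C(C)C | target

**Total steps:** 5. **Longest linear sequence:** 4 (1 → 3 → 7 → 9 → 10, or 4 → 6 → 7 → 9 → 10).

**Steps most likely to fail, with fallbacks**
1. Step 3. The donor‑substituted chromone may react sluggishly, the product ketone may undergo 1,2‑over‑addition, or ee may be insufficient. Fallback: form the pyranone ring by asymmetric oxa‑Michael addition instead. This means Knoevenagel condensation of tert‑butyl 3‑(2‑hydroxy‑4‑silyloxyphenyl)‑3‑oxopropanoate with 3,5‑dibromo‑4‑methoxybenzaldehyde, cinchona‑thiourea‑catalysed 6‑endo cyclisation, then acid‑mediated ester cleavage and decarboxylation, rejoining the route at the dibromoflavanone.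
2. Step 4. The double coupling may stall at the mono‑prenyl stage, give reverse‑prenyl isomers, or erode ee at 100 °C. Fallback: install the prenyl groups before the stereocentre exists. Isolate the pinacol boronate from Step 1 before periodate cleavage, Stille‑couple it, hydrolyse to (4‑methoxy‑3,5‑diprenylphenyl)boronic acid, and use that in Step 3 so that only desilylation follows.
3. Step 1. The one‑pot borylation/oxidative hydrolysis may give protodeboronation or a boronic acid that is hard to purify. Fallback: halogen–metal exchange instead of C–H borylation. Convert 4‑iodophenol to 2,6‑dibromo‑4‑iodoanisole (Br2, then MeI/K2CO3), then selective I/Mg exchange (iPrMgCl·LiCl, −40 °C), B(OMe)3 and acidic work‑up.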